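Ring A (C4a–C5–C6–C7–C8–C8a) is a phloroglucinol whose oxygens O1, 7-OMe and 5-OH all differ and whose C8 carries the chain. It is therefore not substituted but built: a chain-bearing 1-methoxyalkyne supplies C7 and C8, a 3-(4-methoxybenzyloxy)cyclobutenone supplies C8a, C4a, C5 and C6. One thermal cascade forms C8–C8a, C6–C7 and C4a–C8a and delivers the arene with O1 free, O7 methylated and O5 as PMB ether, so no selective protection is needed. The alkyne comes from (R)-limonene oxide, which already holds C2″; C2 is set afterwards by Rh-catalysed aryl addition to the chromone.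

Key step: step 8

Remark 1: commercial (+)-limonene 1,2-oxide (cis/trans mixture at C1/C2, made from (R)-limonene) is taken as the chiral starting material; both epoxide epimers give the same keto aldehyde.
Remark 2: the Rh/(S)-bisphosphine catalyst is assumed to attack the chromone on the same face as it attacks 2-cyclohexenone, which gives 2S; should a model run show the opposite sense, the (R)-ligand would be used.

Step 1
Reactants: 1 (4R)-limonene 1,2-oxide (cis/trans mixture)
Product: 2 (3R)-6-oxo-3-(prop-1-en-2-yl)heptanal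
Conditions: H5IO6 (1.2 equiv), THF/H2O, 0 °C → rt
Reagents that add atoms: water, O
Why: Periodic acid hydrolyses the epoxide to the diol and cleaves it in the same flask (Malaprade glycol cleavage), turning C1 into the methyl ketone and C2 into the aldehyde while the isopropenyl group and C4 (the future C2″) are untouched, so both epoxide epimers converge.

Step 2
Reactants: 2 (3R)-6-oxo-3-(prop-1-en-2-yl)heptanal
Product: 3 (3R)-6-oxo-3-(prop-1-en-2-yl)heptanoic acid
Conditions: NaClO2, NaH2PO4, 2-methyl-2-butene, t-BuOH/H2O, 0 °C → rt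
Reagents that add atoms: sodium chlorite, [Na+].[O-]Cl=O
Why: The Pinnick oxidation converts only the aldehyde, the excess 2-methyl-2-butene traps HOCl before it can reach the isopropenyl group, and the stereocentre is β to the carbonyl and cannot epimerise.

Step 3
Reactants: 3 (3R)-6-oxo-3-(prop-1-en-2-yl)heptanoic acid
Product: 4 (3R)-6-hydroxy-6-methyl-3-(prop-1-en-2-yl)heptanoic acid
Conditions: MeMgBr (3.2 equiv), THF, −20 → 0 °C; aq. NH4Cl
Reagents that add atoms: methylmagnesium bromide, C[Mg]Br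
Why: In this Grignard addition the first equivalent forms the magnesium carboxylate, which is inert at 0 °C and so protects the acid, while further reagent adds to the methyl ketone to give the gem-dimethyl carbinol of the side chain.

Step 4
Reactants: 4 (3R)-6-hydroxy-6-methyl-3-(prop-1-en-2-yl)heptanoic acid
Product: 6 (3R)-6-methyl-3-(prop-1-en-2-yl)-6-[(triethylsilyl)oxy]heptanoic acid, via bis-silylated silyl ester 5 (not isolated)
Conditions: TESOTf (2.3 equiv), 2,6-lutidine, CH2Cl2, −40 → 0 °C; then K2CO3, MeOH/H2O, rt; pH 5 work-up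
Reagents that add atoms: triethylsilyl trifluoromethanesulfonate, CC[Si](CC)(CC)OS(=O)(=O)C(F)(F)F
Why: Silyl triflate silylation covers the hindered tertiary alcohol (and the acid), and the silyl ester, far more labile than the tertiary silyl ether, is then cleaved by mild basic methanolysis.

Step 5
Reactants: 6 (3R)-6-methyl-3-(prop-1-en-2-yl)-6-[(triethylsilyl)oxy]heptanoic acid
Product: 8 (3S)-3-(iodomethyl)-2,6-dimethyl-6-[(triethylsilyl)oxy]hept-1-ene, via Barton ester 7 (not isolated)
Conditions: 1-hydroxypyridine-2(1H)-thione, DCC, cat. DMAP, CH2Cl2, 0 °C → rt, dark; then CHI3, cyclohexene/PhH, W lamp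
Reagents that add atoms: iodoform, IC(I)I (iodine of 8); 1-hydroxypyridine-2(1H)-thione, On1ccccc1=S (held in intermediate 7 only)
Why: In this Barton decarboxylative iodination the primary radical left after loss of CO2 is trapped by iodine transfer from iodoform faster than it can undergo the homoallyl/cyclopropylcarbinyl 1,2-vinyl shift, the alkene-tolerant chain avoids I2 (no iodolactonisation), and the stereocentre is never a radical site.

Step 6
Reactants: 9 chloroacetaldehyde dimethyl acetal; 8 (3S)-3-(iodomethyl)-2,6-dimethyl-6-[(triethylsilyl)oxy]hept-1-ene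
Product: 11 (4R)-1-methoxy-7-methyl-4-(prop-1-en-2-yl)-7-[(triethylsilyl)oxy]oct-1-yne, via lithium methoxyacetylide 10 (not isolated)
Conditions: 9 (2.5 equiv), LiNEt2 (from Et2NH/n-BuLi, 7.6 equiv), THF, 0 °C; then 8, DMPU, 0 °C → rt; chromatography on Et3N-deactivated silica
Reagents that add atoms: lithium diethylamide, [Li]N(CC)CC (lithium of intermediate 10 only)
Why: Threefold amide-induced elimination/deprotonation of the chloroacetal gives lithium methoxyacetylide, and its SN2 alkylation by the primary iodide in a dipolar aprotic medium (acetylide alkylation) gives the ynol ether without touching the stereocentre.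

Step 7
Reactants: 12 3-ethoxycyclobut-2-en-1-one; 13 4-methoxybenzyl alcohol
Product: 14 3-[(4-methoxybenzyl)oxy]cyclobut-2-en-1-one
Conditions: 13 (3 equiv), PPTS (10 mol %), toluene, 40 °C, reduced pressure (EtOH removed)
Reagents that add atoms: none
Why: Acid-catalysed alkoxy exchange of a vinylogous ester (addition–elimination at the β-carbon) is driven to the PMB ether by removing the more volatile ethanol, at a temperature below that of cyclobutenone ring opening.

Step 8
Reactants: 11 (4R)-1-methoxy-7-methyl-4-(prop-1-en-2-yl)-7-[(triethylsilyl)oxy]oct-1-yne; 14 3-[(4-methoxybenzyl)oxy]cyclobut-2-en-1-one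
Product: 19 3-methoxy-5-[(4-methoxybenzyl)oxy]-2-{(2R)-5-methyl-2-(prop-1-en-2-yl)-5-[(triethylsilyl)oxy]hexyl}phenol, via vinylketene 15 (not isolated), via vinylcyclobutenone adduct 16 (not isolated), via dienylketene 17 (not isolated), via cyclohexadienone 18 (not isolated)
Conditions: 14 (1.5 equiv), toluene (0.3 M), 80 °C then 110 °C, Ar; then K2CO3, MeOH, rt
Reagents that add atoms: none
Why: Heating opens 14 by 4π-electrocyclic cleavage to vinylketene 15, which adds [2+2] to the ynol ether to give 16; a second 4π opening gives dienylketene 17, thermal 6π-electrocyclisation (C4a–C8a) gives dienone 18, and tautomerisation gives phenol 19. This is a Danheiser benzannulation of a cyclobutenone with an alkoxyalkyne, the 3-alkoxy group on the cyclobutenone being its less common feature. Ring A, the only ring formed, closes by the disrotatory 6π-electrocyclic step; no stereocentre is created and C2″ is a spectator. The one selectivity needed is the orientation of the [2+2] step: the nucleophilic alkyl-bearing alkyne carbon (C8) bonds to the electrophilic ketene carbon (C8a) and the oxygen-bearing carbon (C7) to the ketene α-carbon (C6), a polarity match that puts the free OH beside the chain, OMe on its other side and OPMB meta. A methoxy ynol ether is chosen because it has no β-hydrogen for retro-ene loss of an alkene, and the neutral medium spares the isopropenyl group, the silyl ether and the PMB ether. The closing mild methanolysis only frees any phenol that was O-acylated by 15.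

Step 9
Reactants: 19 3-methoxy-5-[(4-methoxybenzyl)oxy]-2-{(2R)-5-methyl-2-(prop-1-en-2-yl)-5-[(triethylsilyl)oxy]hexyl}phenol
Product: 20 2-hydroxy-4-methoxy-6-[(4-methoxybenzyl)oxy]-3-{(2R)-5-methyl-2-(prop-1-en-2-yl)-5-[(triethylsilyl)oxy]hexyl}benzaldehyde
Conditions: MgCl2, Et3N, (CH2O)n, MeCN, 80 °C; 5 % citric acid work-up
Reagents that add atoms: paraformaldehyde, C=O
Why: In the Casnati–Skattebøl ortho-formylation the magnesium phenoxide delivers formaldehyde through a chelated transition state to the only free ortho position (C4a) and not to the position between OMe and OPMB, and hydride transfer to a second formaldehyde gives the aldehyde under basic conditions that the PMB and silyl ethers tolerate.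

Step 10
Reactants: 20 2-hydroxy-4-methoxy-6-[(4-methoxybenzyl)oxy]-3-{(2R)-5-methyl-2-(prop-1-en-2-yl)-5-[(triethylsilyl)oxy]hexyl}benzaldehyde
Product: 21 1-(2-hydroxy-4-methoxy-6-[(4-methoxybenzyl)oxy]-3-{(2R)-5-methyl-2-(prop-1-en-2-yl)-5-[(triethylsilyl)oxy]hexyl}phenyl)prop-2-yn-1-ol (both carbinol epimers)
Conditions: HC≡CMgBr (3.5 equiv), THF, 0 °C → rt; aq. NH4Cl; used crude
Reagents that add atoms: ethynylmagnesium bromide, C#C[Mg]Br
Why: Grignard 1,2-addition to the aldehyde (after one equivalent has formed the phenoxide) brings in C2 and C3, and the new carbinol centre needs no control because it is oxidised in the next step.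

Step 11
Reactants: 21 1-(2-hydroxy-4-methoxy-6-[(4-methoxybenzyl)oxy]-3-{(2R)-5-methyl-2-(prop-1-en-2-yl)-5-[(triethylsilyl)oxy]hexyl}phenyl)prop-2-yn-1-ol
Product: 23 7-methoxy-5-[(4-methoxybenzyl)oxy]-8-{(2R)-5-methyl-2-(prop-1-en-2-yl)-5-[(triethylsilyl)oxy]hexyl}-4H-chromen-4-one, via ynone 22 (not isolated)
Conditions: activated MnO2, CH2Cl2, rt; filter; then K2CO3 (0.2 equiv), acetone, rt
Reagents that add atoms: none
Why: MnO2 oxidises the benzylic propargylic alcohol selectively, and the o-hydroxyaryl ynone closes ring C by 6-endo-dig oxa-Michael addition of O1 to the terminal alkyne carbon (C2).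

Step 12
Reactants: 24 4-bromoresorcinol
Product: 25 1-bromo-2,4-bis(tert-butyldimethylsilyloxy)benzene
Conditions: TBSCl (2.4 equiv), imidazole, DMF, rt
Reagents that add atoms: tert-butyldimethylsilyl chloride, CC(C)(C)[Si](C)(C)Cl
Why: Standard imidazole-mediated silylation gives B-ring protecting groups that can later be removed by fluoride without acid or base.

Step 13
Reactants: 25 1-bromo-2,4-bis(tert-butyldimethylsilyloxy)benzene
Product: 28 [2,4-bis(tert-butyldimethylsilyloxy)phenyl]boronic acid, via aryllithium 26 (not isolated), via lithium aryltriisopropoxyborate 27 (not isolated)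
Conditions: B(Oi-Pr)3 (1.5 equiv), n-BuLi (1.2 equiv) added last, THF/toluene, −78 → −20 °C; aq. NH4Cl
Reagents that add atoms: triisopropyl borate, CC(C)OB(OC(C)C)OC(C)C; water, O; n-butyllithium, [Li]CCCC (lithium of intermediates 26 and 27 only)
Why: Bromine–lithium exchange with the borate already present (in situ quench) traps the ortho-lithio aryl silyl ether before a retro-Brook silyl shift can occur, and neutral hydrolysis of the borate gives the boronic acid.

Step 14
Reactants: 23 7-methoxy-5-[(4-methoxybenzyl)oxy]-8-{(2R)-5-methyl-2-(prop-1-en-2-yl)-5-[(triethylsilyl)oxy]hexyl}-4H-chromen-4-one; 28 [2,4-bis(tert-butyldimethylsilyloxy)phenyl]boronic acid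
Product: 29 (2S)-2-[2,4-bis(tert-butyldimethylsilyloxy)phenyl]-7-methoxy-5-[(4-methoxybenzyl)oxy]-8-{(2R)-5-methyl-2-(prop-1-en-2-yl)-5-[(triethylsilyl)oxy]hexyl}-2,3-dihydro-4H-chromen-4-one
Conditions: 28 (3 equiv), [RhCl(C2H4)2]2 (2.5 mol %), (S)-MeO-F12-BIPHEP (6 mol %), aq. KOH (10 mol %), toluene/H2O 10:1, 30 °C
Reagents that add atoms: none
Why: In this Hayashi–Miyaura asymmetric 1,4-addition the aryl–Rh(I) species carrying the electron-poor (S)-bisphosphine inserts the C2=C3 bond of the chromone on one face and the oxa-π-allyl is protonated by water, so C2 is set as S by the catalyst alone, the distant C2″ centre exerting no influence.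

Step 15
Reactants: 29 (2S)-2-[2,4-bis(tert-butyldimethylsilyloxy)phenyl]-7-methoxy-5-[(4-methoxybenzyl)oxy]-8-{(2R)-5-methyl-2-(prop-1-en-2-yl)-5-[(triethylsilyl)oxy]hexyl}-2,3-dihydro-4H-chromen-4-one
Product: 30 (2S)-2-[2,4-bis(tert-butyldimethylsilyloxy)phenyl]-5-hydroxy-7-methoxy-8-{(2R)-5-methyl-2-(prop-1-en-2-yl)-5-[(triethylsilyl)oxy]hexyl}-2,3-dihydro-4H-chromen-4-one
Conditions: MgBr2·OEt2 (3 equiv), Me2S (10 equiv), CH2Cl2, 0 °C → rt
Reagents that add atoms: none
Why: Chelation of magnesium between C4=O and O5 activates only the peri PMB ether for Lewis-acid cleavage with dimethyl sulfide as benzyl acceptor, a non-oxidative, non-protic removal that leaves the C2–H benzylic ether, the isopropenyl group and the silyl ethers alone and is run while the B ring is still silylated and hence not a nucleophilic resorcinol.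

Step 16
Reactants: 30 (2S)-2-[2,4-bis(tert-butyldimethylsilyloxy)phenyl]-5-hydroxy-7-methoxy-8-{(2R)-5-methyl-2-(prop-1-en-2-yl)-5-[(triethylsilyl)oxy]hexyl}-2,3-dihydro-4H-chromen-4-one
Product: 31 (2S)-2-(2,4-dihydroxyphenyl)-5-hydroxy-8-[(2R)-5-hydroxy-5-methyl-2-(prop-1-en-2-yl)hexyl]-7-methoxy-2,3-dihydro-4H-chromen-4-one
Conditions: HF·pyridine, pyridine, THF, 0 °C → rt; pH 7 buffer work-up
Reagents that add atoms: none
Why: Buffered fluoride desilylation removes both aryl silyl ethers and the tertiary silyl ether in one operation without the strong acid that would add to the isopropenyl group or ionise the tertiary alcohol and without the base that would epimerise C2 by retro-oxa-Michael opening.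

Compound list
1 | (4R)-limonene 1,2-oxide, (4R)-1-methyl-4-(prop-1-en-2-yl)-7-oxabicyclo[4.1.0]heptane, cis/trans mixture | C=C(C)[C@@H]1CCC2(C)OC2C1 | starting material
2 | (3R)-6-oxo-3-(prop-1-en-2-yl)heptanal | C=C(C)[C@H](CCC(C)=O)CC=O | intermediate
3 | (3R)-6-oxo-3-(prop-1-en-2-yl)heptanoic acid | C=C(C)[C@H](CCC(C)=O)CC(=O)O | intermediate
4 | (3R)-6-hydroxy-6-methyl-3-(prop-1-en-2-yl)heptanoic acid | C=C(C)[C@H](CCC(C)(C)O)CC(=O)O | intermediate
5 | triethylsilyl (3R)-6-methyl-3-(prop-1-en-2-yl)-6-[(triethylsilyl)oxy]heptanoate | C=C(C)[C@H](CCC(C)(C)O[Si](CC)(CC)CC)CC(=O)O[Si](CC)(CC)CC | intermediate (not isolated)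
6 | (3R)-6-methyl-3-(prop-1-en-2-yl)-6-[(triethylsilyl)oxy]heptanoic acid | C=C(C)[C@H](CCC(C)(C)O[Si](CC)(CC)CC)CC(=O)O | intermediate
7 | 2-thioxopyridin-1(2H)-yl (3R)-6-methyl-3-(prop-1-en-2-yl)-6-[(triethylsilyl)oxy]heptanoate | C=C(C)[C@H](CCC(C)(C)O[Si](CC)(CC)CC)CC(=O)On1ccccc1=S | intermediate (not isolated)
8 | (3S)-3-(iodomethyl)-2,6-dimethyl-6-[(triethylsilyl)oxy]hept-1-ene | C=C(C)[C@H](CCC(C)(C)O[Si](CC)(CC)CC)CI | intermediate
9 | chloroacetaldehyde dimethyl acetal | COC(CCl)OC | starting material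
10 | lithium methoxyacetylide | [Li]C#COC | intermediate (not isolated)
11 | (4R)-1-methoxy-7-methyl-4-(prop-1-en-2-yl)-7-[(triethylsilyl)oxy]oct-1-yne | C=C(C)[C@H](CCC(C)(C)O[Si](CC)(CC)CC)CC#COC | intermediate
12 | 3-ethoxycyclobut-2-en-1-one | CCOC1=CC(=O)C1 | starting material
13 | 4-methoxybenzyl alcohol | COc1ccc(CO)cc1 | starting material
14 | 3-[(4-methoxybenzyl)oxy]cyclobut-2-en-1-one | O=C1C=C(OCc2ccc(OC)cc2)C1 | intermediate
15 | 3-[(4-methoxybenzyl)oxy]buta-1,3-dien-1-one (vinylketene) | O=C=CC(=C)OCc1ccc(OC)cc1 | intermediate (not isolated)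
16 | 3-methoxy-4-{1-[(4-methoxybenzyl)oxy]ethenyl}-2-{(2R)-5-methyl-2-(prop-1-en-2-yl)-5-[(triethylsilyl)oxy]hexyl}cyclobut-2-en-1-one (both C4 epimers) | C=C(C)[C@H](CCC(C)(C)O[Si](CC)(CC)CC)CC1=C(OC)C(C(=C)OCc2ccc(OC)cc2)C1=O | intermediate (not isolated)
17 | 3-methoxy-5-[(4-methoxybenzyl)oxy]-2-{(2R)-5-methyl-2-(prop-1-en-2-yl)-5-[(triethylsilyl)oxy]hexyl}hexa-1,3,5-trien-1-one (dienylketene; ketene carbon and vinyl group cis on C3=C4) | C=C(C)[C@H](CCC(C)(C)O[Si](CC)(CC)CC)CC(=C=O)/C(OC)=C\C(=C)OCc1ccc(OC)cc1 | intermediate (not isolated)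
18 | 3-methoxy-5-[(4-methoxybenzyl)oxy]-2-{(2R)-5-methyl-2-(prop-1-en-2-yl)-5-[(triethylsilyl)oxy]hexyl}cyclohexa-2,4-dien-1-one | C=C(C)[C@H](CCC(C)(C)O[Si](CC)(CC)CC)CC1=C(OC)C=C(OCc2ccc(OC)cc2)CC1=O | intermediate (not isolated)
19 | 3-methoxy-5-[(4-methoxybenzyl)oxy]-2-{(2R)-5-methyl-2-(prop-1-en-2-yl)-5-[(triethylsilyl)oxy]hexyl}phenol | C=C(C)[C@H](CCC(C)(C)O[Si](CC)(CC)CC)Cc1c(OC)cc(OCc2ccc(OC)cc2)cc1O | intermediate
20 | 2-hydroxy-4-methoxy-6-[(4-methoxybenzyl)oxy]-3-{(2R)-5-methyl-2-(prop-1-en-2-yl)-5-[(triethylsilyl)oxy]hexyl}benzaldehyde | C=C(C)[C@H](CCC(C)(C)O[Si](CC)(CC)CC)Cc1c(OC)cc(OCc2ccc(OC)cc2)c(C=O)c1O | intermediate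
21 | 1-(2-hydroxy-4-methoxy-6-[(4-methoxybenzyl)oxy]-3-{(2R)-5-methyl-2-(prop-1-en-2-yl)-5-[(triethylsilyl)oxy]hexyl}phenyl)prop-2-yn-1-ol (both carbinol epimers) | C=C(C)[C@H](CCC(C)(C)O[Si](CC)(CC)CC)Cc1c(OC)cc(OCc2ccc(OC)cc2)c(C(O)C#C)c1O | intermediate
22 | 1-(2-hydroxy-4-methoxy-6-[(4-methoxybenzyl)oxy]-3-{(2R)-5-methyl-2-(prop-1-en-2-yl)-5-[(triethylsilyl)oxy]hexyl}phenyl)prop-2-yn-1-one | C=C(C)[C@H](CCC(C)(C)O[Si](CC)(CC)CC)Cc1c(OC)cc(OCc2ccc(OC)cc2)c(C(=O)C#C)c1O | intermediate (not isolated)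
23 | 7-methoxy-5-[(4-methoxybenzyl)oxy]-8-{(2R)-5-methyl-2-(prop-1-en-2-yl)-5-[(triethylsilyl)oxy]hexyl}-4H-chromen-4-one | C=C(C)[C@H](CCC(C)(C)O[Si](CC)(CC)CC)Cc1c(OC)cc(OCc2ccc(OC)cc2)c2c1OC=CC2=O | intermediate
24 | 4-bromoresorcinol | Oc1ccc(Br)c(O)c1 | starting material
25 | 1-bromo-2,4-bis(tert-butyldimethylsilyloxy)benzene | CC(C)(C)[Si](C)(C)Oc1ccc(Br)c(O[Si](C)(C)C(C)(C)C)c1 | intermediate
26 | [2,4-bis(tert-butyldimethylsilyloxy)phenyl]lithium | [Li]c1ccc(O[Si](C)(C)C(C)(C)C)cc1O[Si](C)(C)C(C)(C)C | intermediate (not isolated)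
27 | lithium [2,4-bis(tert-butyldimethylsilyloxy)phenyl]triisopropoxyborate | CC(C)O[B-](OC(C)C)(OC(C)C)c1ccc(O[Si](C)(C)C(C)(C)C)cc1O[Si](C)(C)C(C)(C)C.[Li+] | intermediate (not isolated)
28 | [2,4-bis(tert-butyldimethylsilyloxy)phenyl]boronic acid | OB(O)c1ccc(O[Si](C)(C)C(C)(C)C)cc1O[Si](C)(C)C(C)(C)C | intermediate
29 | (2S)-2-[2,4-bis(tert-butyldimethylsilyloxy)phenyl]-7-methoxy-5-[(4-methoxybenzyl)oxy]-8-{(2R)-5-methyl-2-(prop-1-en-2-yl)-5-[(triethylsilyl)oxy]hexyl}-2,3-dihydro-4H-chromen-4-one | C=C(C)[C@H](CCC(C)(C)O[Si](CC)(CC)CC)Cc1c(OC)cc(OCc2ccc(OC)cc2)c2c1O[C@H](c1ccc(O[Si](C)(C)C(C)(C)C)cc1O[Si](C)(C)C(C)(C)C)CC2=O | intermediate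
30 | (2S)-2-[2,4-bis(tert-butyldimethylsilyloxy)phenyl]-5-hydroxy-7-methoxy-8-{(2R)-5-methyl-2-(prop-1-en-2-yl)-5-[(triethylsilyl)oxy]hexyl}-2,3-dihydro-4H-chromen-4-one | C=C(C)[C@H](CCC(C)(C)O[Si](CC)(CC)CC)Cc1c(OC)cc(O)c2c1O[C@H](c1ccc(O[Si](C)(C)C(C)(C)C)cc1O[Si](C)(C)C(C)(C)C)CC2=O | intermediate
31 | (2S)-2-(2,4-dihydroxyphenyl)-5-hydroxy-8-[(2R)-5-hydroxy-5-methyl-2-(prop-1-en-2-yl)hexyl]-7-methoxy-2,3-dihydro-4H-chromen-4-one | C=C(C)[C@H](CCC(C)(C)O)Cc1c(OC)cc(O)c2c1O[C@H](c1ccc(O)cc1O)CC2=O | target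

Total step count: 16.
Longest linear sequence: 13 steps (steps 1–6, 8–11, 14–16). Step 7 and steps 12–13 are side branches.

Steps most likely to fail

Step 8. Ring opening of the 3-alkoxycyclobutenone may be too slow or too reversible at temperatures the ynol ether tolerates, so that ketene dimerisation and O-acylation of the phenol already formed outrun the [2+2] step. The fallback releases the same ketene at room temperature by 1,4-dehydrochlorination instead of electrocyclic opening. It sets out from 13: phosphine-catalysed oxa-Michael addition of 13 to methyl but-2-ynoate (cat. PMe3) should give methyl (E)-3-[(4-methoxybenzyl)oxy]but-2-enoate F1. Saponification with LiOH gives (E)-3-[(4-methoxybenzyl)oxy]but-2-enoic acid F2, and 1-chloro-N,N,2-trimethylpropenylamine converts it under neutral conditions into (E)-3-[(4-methoxybenzyl)oxy]but-2-enoyl chloride F3. Slow addition of Et3N to F3 and 11 in toluene generates 15, which 11 traps as 16; brief warming carries 16 through 17 and 18, and the route is rejoined at 19.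

Step 6. E2 loss of HI (the β-hydrogen is tertiary and allylic) may compete with SN2 displacement at the β-branched carbon and consume the iodide as a diene. The fallback keeps the carboxyl carbon as the alkyne carbon and so also bypasses step 5. It sets out from 6: coupling with N,O-dimethylhydroxylamine (EDC, NMM) gives (3R)-N-methoxy-N,6-dimethyl-3-(prop-1-en-2-yl)-6-[(triethylsilyl)oxy]heptanamide F4. Methoxymethyllithium (from Bu3SnCH2OMe and n-BuLi, −78 °C) gives (4R)-1-methoxy-7-methyl-4-(prop-1-en-2-yl)-7-[(triethylsilyl)oxy]octan-2-one F5. Enolisation toward the methoxy-bearing carbon with LiHMDS and trapping with PhNTf2 gives (1Z,4R)-1-methoxy-7-methyl-4-(prop-1-en-2-yl)-7-[(triethylsilyl)oxy]oct-1-en-2-yl trifluoromethanesulfonate F6. Anti-elimination with KOt-Bu at low temperature (the known enol-triflate route to ynol ethers) returns to the route at 11.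

Step 14. Protodeboronation of the electron-rich, ortho-oxygenated boronic acid in the protic medium may outpace insertion of the electron-rich chromone, giving low conversion, and a slow reaction also invites erosion of selectivity by retro-oxa-Michael opening. The fallback is an aprotic, silyl-assisted arylzinc addition of known type (Rh/BINAP with chlorotrimethylsilane, established for cyclic enones and 4-quinolones). It sets out from 25 and 23: 25 is converted via 26 (t-BuLi, −78 °C, immediate addition of ZnCl2) into [2,4-bis(tert-butyldimethylsilyloxy)phenyl]zinc chloride F7. With [RhCl((S)-binap)]2 and TMSCl in THF at 20 °C, F7 should add to 23 to give the silyl enol ether (2S)-2-[2,4-bis(tert-butyldimethylsilyloxy)phenyl]-7-methoxy-5-[(4-methoxybenzyl)oxy]-8-{(2R)-5-methyl-2-(prop-1-en-2-yl)-5-[(triethylsilyl)oxy]hexyl}-4-[(trimethylsilyl)oxy]-2H-chromene F8. Mild aqueous hydrolysis of F8 rejoins the route at 29.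

Further compounds
F1 | step 8 | methyl (E)-3-[(4-methoxybenzyl)oxy]but-2-enoate | COC(=O)/C=C(\C)OCc1ccc(OC)cc1
F2 | step 8 | (E)-3-[(4-methoxybenzyl)oxy]but-2-enoic acid | OC(=O)/C=C(\C)OCc1ccc(OC)cc1
F3 | step 8 | (E)-3-[(4-methoxybenzyl)oxy]but-2-enoyl chloride | ClC(=O)/C=C(\C)OCc1ccc(OC)cc1
F4 | step 6 | (3R)-N-methoxy-N,6-dimethyl-3-(prop-1-en-2-yl)-6-[(triethylsilyl)oxy]heptanamide | C=C(C)[C@H](CCC(C)(C)O[Si](CC)(CC)CC)CC(=O)N(C)OC
F5 | step 6 | (4R)-1-methoxy-7-methyl-4-(prop-1-en-2-yl)-7-[(triethylsilyl)oxy]octan-2-one | C=C(C)[C@H](CCC(C)(C)O[Si](CC)(CC)CC)CC(=O)COC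
F6 | step 6 | (1Z,4R)-1-methoxy-7-methyl-4-(prop-1-en-2-yl)-7-[(triethylsilyl)oxy]oct-1-en-2-yl trifluoromethanesulfonate | C=C(C)[C@H](CCC(C)(C)O[Si](CC)(CC)CC)C/C(OS(=O)(=O)C(F)(F)F)=C/OC
F7 | step 14 | [2,4-bis(tert-butyldimethylsilyloxy)phenyl]zinc chloride | Cl[Zn]c1ccc(O[Si](C)(C)C(C)(C)C)cc1O[Si](C)(C)C(C)(C)C
F8 | step 14 | (2S)-2-[2,4-bis(tert-butyldimethylsilyloxy)phenyl]-7-methoxy-5-[(4-methoxybenzyl)oxy]-8-{(2R)-5-methyl-2-(prop-1-en-2-yl)-5-[(triethylsilyl)oxy]hexyl}-4-[(trimethylsilyl)oxy]-2H-chromene | C=C(C)[C@H](CCC(C)(C)O[Si](CC)(CC)CC)Cc1c(OC)cc(OCc2ccc(OC)cc2)c2c1O[C@H](c1ccc(O[Si](C)(C)C(C)(C)C)cc1O[Si](C)(C)C(C)(C)C)C=C2O[Si](C)(C)C
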